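The five-membered ring is cut at C4–C5 and C1–C2 (C1 quaternary fusion carbon, C5 fusion CH, C4 isopropyl carbinol). Because C5 and C1 lie β and α to the C10 oxygen of the seven-membered ring, a C10 ketone lets both bonds form in one flask. An alkenylcuprate adds to C5 of a cross-conjugated cycloheptadienone anti to the C6 silyl ether, and the C10 enolate is allylated at C1 anti to C5, fixing the trans C1/C5 fusion pair and the quaternary methyl carbon. The precursor is (S)-4-silyloxy-2,6-dimethylcyclohepta-2,6-dienone, which already carries C6–O, C8=C9 and C10=O; its second enone survives as the masked C10 allylic ester. Ring-closing metathesis, hydration, reduction and acylation finish the target.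

Key step: step 9

Remark on numbering and faces: ring atoms are C1 (quaternary, methyl-bearing fusion carbon), C2 and C3 (methylenes), C4 (isopropyl carbinol), C5 (fusion CH), C6 (ester carbinol next to C5), C7 (methylene), C8=C9 (alkene, methyl on C8) and C10 (ester carbinol next to C1). The target is read as the 1S,4R,5S,6S,10R isomer, with H5, C6–O, C10–O and the C4 isopropyl group on one face (the H5 face) and the C1 methyl and C4 hydroxyl on the other (the methyl face).

Assumption: in the trans-fused bicycle the C1 methyl group is axial and shields its own face of the C10 carbonyl and of the C3=C4 bond; steps 11 and 12 are designed around this.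

Step 1
Reactants: 1 (S)-trityl glycidyl ether; 2 isopropenylmagnesium bromide
Product: 3 (S)-4-methyl-1-(trityloxy)pent-4-en-2-ol
Conditions: 2 (1.5 equiv), CuI (10 mol %), THF, −30 → 0 °C; aq. NH4Cl
Reagents that add atoms: isopropenylmagnesium bromide (2), CC(=C)[Mg]Br
Why: Copper-catalysed Grignard opening of the terminal epoxide (SN2 at the unsubstituted carbon) should give the homoallylic alcohol with the future C6 carbinol centre carried over unchanged from the glycidyl ether.

Step 2
Reactants: 3 (S)-4-methyl-1-(trityloxy)pent-4-en-2-ol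
Product: 4 (S)-tert-butyldimethyl{[4-methyl-1-(trityloxy)pent-4-en-2-yl]oxy}silane
Conditions: TBSCl, imidazole, DMF, rt
Reagents that add atoms: tert-butyldimethylsilyl chloride, CC(C)(C)[Si](C)(C)Cl
Why: Imidazole-promoted silylation of a secondary alcohol is routine and installs the bulky spectator group that later steers the cuprate to the opposite face of C5.

Step 3
Reactants: 4 (S)-tert-butyldimethyl{[4-methyl-1-(trityloxy)pent-4-en-2-yl]oxy}silane
Product: 5 (S)-2-[(tert-butyldimethylsilyl)oxy]-4-methylpent-4-en-1-ol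
Conditions: p-TsOH·H2O (10 mol %), MeOH/CH2Cl2 (1:1), 0 °C
Reagents that add atoms: none
Why: Acid-catalysed methanolysis (solvolytic detritylation through the trityl cation, trapped as its methyl ether) should cleave the primary trityl ether well before the secondary silyl ether or the alkene is touched at 0 °C.

Step 4
Reactants: 5 (S)-2-[(tert-butyldimethylsilyl)oxy]-4-methylpent-4-en-1-ol
Product: 6 (S)-2-[(tert-butyldimethylsilyl)oxy]-4-methylpent-4-enal
Conditions: Dess–Martin periodinane, NaHCO3, CH2Cl2, 0 °C → rt; used crude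
Reagents that add atoms: none
Why: Buffered Dess–Martin oxidation stops at the aldehyde under near-neutral conditions, so the α-silyloxy stereocentre should not epimerise if the crude aldehyde is used at once.

Step 5
Reactants: 6 (S)-2-[(tert-butyldimethylsilyl)oxy]-4-methylpent-4-enal; 7 ethyl 2-[bis(2,2,2-trifluoroethoxy)phosphoryl]propanoate
Product: 8 ethyl (S,Z)-4-[(tert-butyldimethylsilyl)oxy]-2,6-dimethylhepta-2,6-dienoate
Conditions: 7, KN(SiMe3)2, 18-crown-6, THF, −78 °C
Reagents that add atoms: ethyl 2-[bis(2,2,2-trifluoroethoxy)phosphoryl]propanoate (7), CCOC(=O)C(C)P(=O)(OCC(F)(F)F)OCC(F)(F)F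
Why: Still–Gennari olefination with the electron-poor trifluoroethyl phosphonate under dissociating potassium/crown conditions should give the (Z)-enoate kinetically, placing C6 and the future C10 carbonyl cis across C1=C5 as the ring demands.

Step 6
Reactants: 8 ethyl (S,Z)-4-[(tert-butyldimethylsilyl)oxy]-2,6-dimethylhepta-2,6-dienoate
Product: 9 (S,Z)-4-[(tert-butyldimethylsilyl)oxy]-N-methoxy-N,2,6-trimethylhepta-2,6-dienamide
Conditions: MeNH(OMe)·HCl, i-PrMgCl, THF, −20 → 0 °C; aq. NH4Cl
Reagents that add atoms: N,O-dimethylhydroxylamine hydrochloride, CNOC.Cl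
Why: Direct ester aminolysis by the chloromagnesium amide of N,O-dimethylhydroxylamine (Weinreb amide formation) proceeds below 0 °C and should leave the Z alkene and the silyl ether untouched.

Step 7
Reactants: 9 (S,Z)-4-[(tert-butyldimethylsilyl)oxy]-N-methoxy-N,2,6-trimethylhepta-2,6-dienamide; 10 vinylmagnesium bromide
Product: 11 (S,Z)-6-[(tert-butyldimethylsilyl)oxy]-4,8-dimethylnona-1,4,8-trien-3-one
Conditions: 10 (1.5 equiv), THF, −20 → 0 °C; inverse quench into cold 1 M HCl
Reagents that add atoms: vinylmagnesium bromide (10), C=C[Mg]Br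
Why: In this Weinreb ketone synthesis the chelated tetrahedral adduct prevents a second addition, and the acidic inverse quench protonates the released amine so that it cannot add to the new vinyl ketone.

Step 8
Reactants: 11 (S,Z)-6-[(tert-butyldimethylsilyl)oxy]-4,8-dimethylnona-1,4,8-trien-3-one
Product: 12 (S)-4-[(tert-butyldimethylsilyl)oxy]-2,6-dimethylcyclohepta-2,6-dien-1-one
Conditions: second-generation Grubbs catalyst (5 mol %), CH2Cl2 (0.005 M), 40 °C
Reagents that add atoms: none
Why: Ring-closing metathesis of the vinyl ketone with the 1,1-disubstituted alkene forms C8=C9 and the seven-membered ring, helped by the Z C1=C5 bond that holds the two ends together and driven by loss of ethylene under neutral conditions that spare the elimination-prone C6 silyl ether.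

Step 9
Reactants: 12 (S)-4-[(tert-butyldimethylsilyl)oxy]-2,6-dimethylcyclohepta-2,6-dien-1-one; 13 2-bromo-3-methylbut-1-ene; 14 allyl bromide
Product: 18 (2S,3S,4S)-2-allyl-4-[(tert-butyldimethylsilyl)oxy]-2,6-dimethyl-3-(3-methylbut-1-en-2-yl)cyclohept-6-en-1-one, via 3-methylbut-1-en-2-yllithium 15 (not isolated), via lithium bis(3-methylbut-1-en-2-yl)cuprate 16 (not isolated), via lithium enolate 17 (not isolated)
Conditions: 13 (2.4 equiv), t-BuLi (4.8 equiv), Et2O, −78 °C; CuI (1.2 equiv), −78 → −40 °C; 12, Et2O, −78 → −50 °C; THF, HMPA, 14 (5 equiv), −78 → −20 °C; aq. NH4Cl/NH3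
Reagents that add atoms: 2-bromo-3-methylbut-1-ene (13), C=C(Br)C(C)C; allyl bromide (14), C=CCBr
Why: The lithium dialkenylcuprate 16 complexes the C1=C5 enone, oxidative addition gives a β-cuprated (formally trivalent copper) enolate and reductive elimination forges C4–C5 and leaves lithium enolate 17, which attacks allyl bromide in an HMPA-assisted SN2 reaction at C1 to form C1–C2. The closest known reaction type is the one-flask conjugate addition of alkenylcuprates to 2-methylcycloalkenones with C-alkylation of the regiodefined enolate to an α-quaternary ketone (three-component coupling). No ring is closed, so no closure mode arises; the two new alkenes are only set up for the later five-membered ring metathesis. C5 is set by cuprate attack on the enone face anti to the C6 silyloxy group (the usual anti addition to γ-silyloxy enones), and C1 by allyl bromide approaching the enolate face opposite the bulky new C5 alkenyl group, which gives the trans C4/C2 pair and leaves the methyl group cis to C4. The step needs regioselection for C5 over C8, which the β-methyl group on C8 secures because cuprates add far more slowly to β,β-disubstituted enones, and C- over O-alkylation without proton transfer, which the soft allylic bromide and the aprotic medium favour. The cold, weakly basic cuprate should also avoid γ-deprotonation at C7 and loss of silanolate towards a tropone.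

Step 10
Reactants: 18 (2S,3S,4S)-2-allyl-4-[(tert-butyldimethylsilyl)oxy]-2,6-dimethyl-3-(3-methylbut-1-en-2-yl)cyclohept-6-en-1-one
Product: 19 (3aS,8S,8aS)-8-[(tert-butyldimethylsilyl)oxy]-1-isopropyl-3a,6-dimethyl-3,3a,8,8a-tetrahydroazulen-4(7H)-one
Conditions: second-generation Grubbs catalyst (5 mol %), CH2Cl2, 40 °C
Reagents that add atoms: none
Why: Ring-closing metathesis starts at the allyl group and closes onto the neighbouring 1,1-disubstituted alkene to give the cyclopentene C3=C4 (five-membered ring closure, ethylene lost), the trans arms on C1 and C5 being both pseudoequatorial and within reach while the conjugated trisubstituted C8=C9 bond stays out.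

Step 11
Reactants: 19 (3aS,8S,8aS)-8-[(tert-butyldimethylsilyl)oxy]-1-isopropyl-3a,6-dimethyl-3,3a,8,8a-tetrahydroazulen-4(7H)-one
Product: 21 (1R,3aS,8S,8aS)-8-[(tert-butyldimethylsilyl)oxy]-1-hydroxy-1-isopropyl-3a,6-dimethyl-2,3,3a,7,8,8a-hexahydroazulen-4(1H)-one, via C3 acetoxymercurio carbinol 20 (not isolated)
Conditions: Hg(OAc)2, THF/H2O (1:1), 0 °C → rt; extractive work-up; crude 20, Bu3SnH, THF, 0 °C → rt
Reagents that add atoms: water, O
Why: In this Markovnikov oxymercuration–demercuration divalent mercury engages only the electron-rich C3=C4 bond, on the H5 face away from the axial C1 methyl group, water opens the mercurinium ion anti at tertiary C4 so that the hydroxyl lands on the methyl face as in the target, and the tin hydride then removes mercury by a radical chain that, unlike a borohydride, does not reduce the C10 enone.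

Step 12
Reactants: 21 (1R,3aS,8S,8aS)-8-[(tert-butyldimethylsilyl)oxy]-1-hydroxy-1-isopropyl-3a,6-dimethyl-2,3,3a,7,8,8a-hexahydroazulen-4(1H)-one
Product: 22 (1R,3aS,4R,8S,8aS)-8-[(tert-butyldimethylsilyl)oxy]-1-isopropyl-3a,6-dimethyl-1,2,3,3a,4,7,8,8a-octahydroazulene-1,4-diol
Conditions: (S)-1-methyl-3,3-diphenyltetrahydro-1H,3H-pyrrolo[1,2-c][1,3,2]oxazaborole (1 equiv), catecholborane (3 equiv), toluene, −78 → −40 °C; MeOH, aq. NaOH
Reagents that add atoms: none
Why: In this Corey–Bakshi–Shibata reduction under reagent control, with quaternary C1 as the large and vinylic C9 as the small flank, the (S)-catalyst should deliver hydride to the methyl face of C10 and give the 10R allylic alcohol on the H5 face, cis to C6–O, which substrate-controlled hydrides attacking anti to the axial C1 methyl group would not be expected to favour.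

Step 13
Reactants: 22 (1R,3aS,4R,8S,8aS)-8-[(tert-butyldimethylsilyl)oxy]-1-isopropyl-3a,6-dimethyl-1,2,3,3a,4,7,8,8a-octahydroazulene-1,4-diol
Product: 23 (1R,3aS,4R,8S,8aS)-1-isopropyl-3a,6-dimethyl-1,2,3,3a,4,7,8,8a-octahydroazulene-1,4,8-triol
Conditions: Bu4NF, THF, 0 °C → rt
Reagents that add atoms: none
Why: Fluoride-mediated desilylation is driven by the strong Si–F bond and should free the C6 alcohol without harming the allylic or tertiary alcohols.

Step 14
Reactants: 23 (1R,3aS,4R,8S,8aS)-1-isopropyl-3a,6-dimethyl-1,2,3,3a,4,7,8,8a-octahydroazulene-1,4,8-triol; 24 angelic acid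
Product: 26 (1R,3aS,4R,8S,8aS)-1-hydroxy-1-isopropyl-3a,6-dimethyl-1,2,3,3a,4,7,8,8a-octahydroazulene-4,8-diyl bis[(Z)-2-methylbut-2-enoate], via angelic 2,4,6-trichlorobenzoic anhydride 25 (not isolated)
Conditions: 24 (6 equiv), 2,4,6-trichlorobenzoyl chloride (6 equiv), Et3N (7 equiv), toluene, rt; then 23, toluene, 80 °C
Reagents that add atoms: angelic acid (24), C/C=C(/C)C(=O)O
Why: Yamaguchi-type mixed-anhydride esterification without a nucleophilic catalyst should acylate both secondary alcohols at the less hindered angeloyl carbonyl without Z-to-E isomerisation to tiglates, while the tertiary C4 hydroxyl is too hindered to react.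

Compound list
1 | (S)-trityl glycidyl ether | C(OC(c1ccccc1)(c1ccccc1)c1ccccc1)[C@@H]1CO1 | starting material
2 | isopropenylmagnesium bromide | CC(=C)[Mg]Br | starting material
3 | (S)-4-methyl-1-(trityloxy)pent-4-en-2-ol | O[C@H](COC(c1ccccc1)(c1ccccc1)c1ccccc1)CC(C)=C | intermediate
4 | (S)-tert-butyldimethyl{[4-methyl-1-(trityloxy)pent-4-en-2-yl]oxy}silane | CC(C)(C)[Si](C)(C)O[C@H](COC(c1ccccc1)(c1ccccc1)c1ccccc1)CC(C)=C | intermediate
5 | (S)-2-[(tert-butyldimethylsilyl)oxy]-4-methylpent-4-en-1-ol | CC(C)(C)[Si](C)(C)O[C@H](CO)CC(C)=C | intermediate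
6 | (S)-2-[(tert-butyldimethylsilyl)oxy]-4-methylpent-4-enal | CC(C)(C)[Si](C)(C)O[C@H](C=O)CC(C)=C | intermediate
7 | ethyl 2-[bis(2,2,2-trifluoroethoxy)phosphoryl]propanoate | CCOC(=O)C(C)P(=O)(OCC(F)(F)F)OCC(F)(F)F | starting material
8 | ethyl (S,Z)-4-[(tert-butyldimethylsilyl)oxy]-2,6-dimethylhepta-2,6-dienoate | CC(C)(C)[Si](C)(C)O[C@H](/C=C(/C)C(=O)OCC)CC(C)=C | intermediate
9 | (S,Z)-4-[(tert-butyldimethylsilyl)oxy]-N-methoxy-N,2,6-trimethylhepta-2,6-dienamide | CC(C)(C)[Si](C)(C)O[C@H](/C=C(/C)C(=O)N(C)OC)CC(C)=C | intermediate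
10 | vinylmagnesium bromide | C=C[Mg]Br | starting material
11 | (S,Z)-6-[(tert-butyldimethylsilyl)oxy]-4,8-dimethylnona-1,4,8-trien-3-one | CC(C)(C)[Si](C)(C)O[C@H](/C=C(/C)C(=O)C=C)CC(C)=C | intermediate
12 | (S)-4-[(tert-butyldimethylsilyl)oxy]-2,6-dimethylcyclohepta-2,6-dien-1-one | CC(C)(C)[Si](C)(C)O[C@H]1CC(C)=CC(=O)C(C)=C1 | intermediate
13 | 2-bromo-3-methylbut-1-ene | C=C(Br)C(C)C | starting material
14 | allyl bromide | C=CCBr | starting material
15 | 3-methylbut-1-en-2-yllithium | [Li]C(=C)C(C)C | intermediate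
16 | lithium bis(3-methylbut-1-en-2-yl)cuprate | [Li+].CC(C)C(=C)[Cu-]C(=C)C(C)C | intermediate
17 | lithium (3S,4S)-4-[(tert-butyldimethylsilyl)oxy]-2,6-dimethyl-3-(3-methylbut-1-en-2-yl)cyclohepta-1,6-dien-1-olate | CC(C)(C)[Si](C)(C)O[C@H]1CC(C)=CC(O[Li])=C(C)[C@@H]1C(=C)C(C)C | intermediate
18 | (2S,3S,4S)-2-allyl-4-[(tert-butyldimethylsilyl)oxy]-2,6-dimethyl-3-(3-methylbut-1-en-2-yl)cyclohept-6-en-1-one | CC(C)(C)[Si](C)(C)O[C@H]1CC(C)=CC(=O)[C@@](C)(CC=C)[C@@H]1C(=C)C(C)C | intermediate
19 | (3aS,8S,8aS)-8-[(tert-butyldimethylsilyl)oxy]-1-isopropyl-3a,6-dimethyl-3,3a,8,8a-tetrahydroazulen-4(7H)-one | CC(C)(C)[Si](C)(C)O[C@H]1CC(C)=CC(=O)[C@@]2(C)CC=C(C(C)C)[C@H]12 | intermediate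
20 | (1R,2R,3aS,8S,8aS)-2-(acetoxymercurio)-8-[(tert-butyldimethylsilyl)oxy]-1-hydroxy-1-isopropyl-3a,6-dimethyl-2,3,3a,7,8,8a-hexahydroazulen-4(1H)-one | CC(C)(C)[Si](C)(C)O[C@H]1CC(C)=CC(=O)[C@@]2(C)C[C@@H]([Hg]OC(C)=O)[C@@](O)(C(C)C)[C@H]12 | intermediate
21 | (1R,3aS,8S,8aS)-8-[(tert-butyldimethylsilyl)oxy]-1-hydroxy-1-isopropyl-3a,6-dimethyl-2,3,3a,7,8,8a-hexahydroazulen-4(1H)-one | CC(C)(C)[Si](C)(C)O[C@H]1CC(C)=CC(=O)[C@@]2(C)CC[C@@](O)(C(C)C)[C@H]12 | intermediate
22 | (1R,3aS,4R,8S,8aS)-8-[(tert-butyldimethylsilyl)oxy]-1-isopropyl-3a,6-dimethyl-1,2,3,3a,4,7,8,8a-octahydroazulene-1,4-diol | CC(C)(C)[Si](C)(C)O[C@H]1CC(C)=C[C@@H](O)[C@@]2(C)CC[C@@](O)(C(C)C)[C@H]12 | intermediate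
23 | (1R,3aS,4R,8S,8aS)-1-isopropyl-3a,6-dimethyl-1,2,3,3a,4,7,8,8a-octahydroazulene-1,4,8-triol | O[C@H]1CC(C)=C[C@@H](O)[C@@]2(C)CC[C@@](O)(C(C)C)[C@H]12 | intermediate
24 | angelic acid, (Z)-2-methylbut-2-enoic acid | C/C=C(/C)C(=O)O | starting material
25 | angelic 2,4,6-trichlorobenzoic anhydride | C/C=C(/C)C(=O)OC(=O)c1c(Cl)cc(Cl)cc1Cl | intermediate
26 | (1R,3aS,4R,8S,8aS)-1-hydroxy-1-isopropyl-3a,6-dimethyl-1,2,3,3a,4,7,8,8a-octahydroazulene-4,8-diyl bis[(Z)-2-methylbut-2-enoate] | C/C=C(/C)C(=O)O[C@H]1CC(C)=C[C@@H](OC(=O)/C(C)=C\C)[C@@]2(C)CC[C@@](O)(C(C)C)[C@H]12 | target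

Total step count: 14. Longest linear sequence: 14 steps (1 → 26).

Steps most likely to fail

Step 9. The hindered enolate may alkylate sluggishly or on oxygen, or be quenched by proton transfer. Base may also trigger loss of the C6 silanolate towards a tropone. The fallback sets out from 12. Cuprate 16 would be added in the presence of Me3SiCl (THF, −78 °C), which speeds the conjugate addition and traps the adduct as (3S,4S)-4-[(tert-butyldimethylsilyl)oxy]-2,6-dimethyl-3-(3-methylbut-1-en-2-yl)-1-[(trimethylsilyl)oxy]cyclohepta-1,6-diene F1. MeLi (THF, 0 °C) would release the copper-free lithium enolate, which allyl chloroformate should O-acylate to allyl (3S,4S)-4-[(tert-butyldimethylsilyl)oxy]-2,6-dimethyl-3-(3-methylbut-1-en-2-yl)cyclohepta-1,6-dien-1-yl carbonate F2. Pd(PPh3)4 (zerovalent palladium, THF, rt) would then bring about decarboxylative Tsuji allylation through a π-allylpalladium enolate pair. This forms C1–C2 on the face anti to the C5 alkenyl group and comes back to the route at 18.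

Step 11. Reversible mercurinium formation may give poor facial selectivity at C4, or the hindered alkene may react incompletely. The fallback sets out from 19. N-Bromosuccinimide in DME/H2O at 0 °C should form the bromonium ion irreversibly on the H5 face, and water should open it anti at tertiary C4. This gives (1R,2R,3aS,8S,8aS)-2-bromo-8-[(tert-butyldimethylsilyl)oxy]-1-hydroxy-1-isopropyl-3a,6-dimethyl-2,3,3a,7,8,8a-hexahydroazulen-4(1H)-one F3. Radical debromination (Bu3SnH, Et3B/air, toluene, rt) would then come back to the route at 21.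

Step 12. The catalyst works against the intrinsic facial bias of the ketone, so facial selectivity at C10 may be poor. The fallback sets out from 21 and accepts substrate control. Luche reduction (NaBH4, CeCl3·7H2O, MeOH, −78 °C) should deliver hydride anti to the axial C1 methyl group and give (1R,3aS,4S,8S,8aS)-8-[(tert-butyldimethylsilyl)oxy]-1-isopropyl-3a,6-dimethyl-1,2,3,3a,4,7,8,8a-octahydroazulene-1,4-diol F4. Mitsunobu inversion (4-nitrobenzoic acid, PPh3, DIAD, toluene, 0 °C → rt) would give (1R,3aS,4R,8S,8aS)-8-[(tert-butyldimethylsilyl)oxy]-1-hydroxy-1-isopropyl-3a,6-dimethyl-1,2,3,3a,4,7,8,8a-octahydroazulen-4-yl 4-nitrobenzoate F5. Methanolysis (K2CO3, MeOH, rt) would come back to the route at 22.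

Further compounds
F1 | step 9 | (3S,4S)-4-[(tert-butyldimethylsilyl)oxy]-2,6-dimethyl-3-(3-methylbut-1-en-2-yl)-1-[(trimethylsilyl)oxy]cyclohepta-1,6-diene | CC(C)(C)[Si](C)(C)O[C@H]1CC(C)=CC(O[Si](C)(C)C)=C(C)[C@@H]1C(=C)C(C)C
F2 | step 9 | allyl (3S,4S)-4-[(tert-butyldimethylsilyl)oxy]-2,6-dimethyl-3-(3-methylbut-1-en-2-yl)cyclohepta-1,6-dien-1-yl carbonate | CC(C)(C)[Si](C)(C)O[C@H]1CC(C)=CC(OC(=O)OCC=C)=C(C)[C@@H]1C(=C)C(C)C
F3 | step 11 | (1R,2R,3aS,8S,8aS)-2-bromo-8-[(tert-butyldimethylsilyl)oxy]-1-hydroxy-1-isopropyl-3a,6-dimethyl-2,3,3a,7,8,8a-hexahydroazulen-4(1H)-one | CC(C)(C)[Si](C)(C)O[C@H]1CC(C)=CC(=O)[C@@]2(C)C[C@@H](Br)[C@@](O)(C(C)C)[C@H]12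
F4 | step 12 | (1R,3aS,4S,8S,8aS)-8-[(tert-butyldimethylsilyl)oxy]-1-isopropyl-3a,6-dimethyl-1,2,3,3a,4,7,8,8a-octahydroazulene-1,4-diol | CC(C)(C)[Si](C)(C)O[C@H]1CC(C)=C[C@H](O)[C@@]2(C)CC[C@@](O)(C(C)C)[C@H]12
F5 | step 12 | (1R,3aS,4R,8S,8aS)-8-[(tert-butyldimethylsilyl)oxy]-1-hydroxy-1-isopropyl-3a,6-dimethyl-1,2,3,3a,4,7,8,8a-octahydroazulen-4-yl 4-nitrobenzoate | CC(C)(C)[Si](C)(C)O[C@H]1CC(C)=C[C@@H](OC(=O)c3ccc(cc3)[N+](=O)[O-])[C@@]2(C)CC[C@@](O)(C(C)C)[C@H]12
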